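**Plan**
- Cuts: first the two ester C–O bonds at O3 and O9 (Z-enoates from ynoates). Then functional-group changes in ring A (3α-carbinol from a 1-en-3-one, C4 methyl from a formyl group). Then C3–C4 and C5–C10 in one retro-[4+2] operation, and last the chain at C4=C5, C7–C11, C6=C7 and C1=C2.
- Enabling feature: ring A (C1–C5, C10) holds four contiguous stereocentres, C3, C4, the quaternary C5 and C10, spread over the trans fusion with ring B (C5–C10). This is the imprint of a cyclohexene made from an (E,E)-1-oxygenated diene C10=C1–C2=C3 and an (E)-enal alkene C4=C5 linked by the four-atom chain C6–C9.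
- Forward order: the chain grows linearly from 2-deoxy-D-ribose (C1, C10, C9, C8, C7) by Wittig (C2, C3), oxidation/Wittig (C6, C5, C14), conjugate addition (C11–C13) and Horner–Wadsworth–Emmons olefination (C4, C15). Rings A and B then close together in a type 1 intramolecular Diels–Alder reaction.
- Stereochemistry: C8 and C9 come from the sugar and C7 from an anti-selective copper-mediated addition steered by C8. C4, C5, C10 and a provisional C3 come from alkene geometry, the endo rule and the C7–C9 triad in the cycloaddition. C3 is reset to the equatorial alcohol by dissolving-metal reduction, and both Z alkenes come from alkyne semihydrogenation.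

Key step: step 9

Remark: every compound carries eremophilane numbers (ring A = C1–C5, C10; ring B = C5–C10; C11–C13 isopropenyl; C14 on C5; C15 on C4); β is the face of the C5 methyl group and α the opposite face; lactol 2 is used as its anomeric mixture.

Step 1
Reactants: 1 2-deoxy-D-ribose
Product: 2 3,4-O-isopropylidene-2-deoxy-D-erythro-pentopyranose (lactol; sugar C1–C5 = C1, C10, C9, C8, C7)
Conditions: 2-methoxypropene (1.2 equiv), PPTS (cat.), EtOAc, 0 °C → rt
Reagents that add atoms: 2-methoxypropene, C=C(C)OC
Why: Kinetic acetonide formation by transketalisation with an enol ether picks the only cis-vicinal diol of the pyranose (O9/O8) and leaves the anomeric hydroxyl free, so that C8 and C9 enter with the configuration of the chiral pool.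

Step 2
Reactants: 2 lactol acetonide; 3 tributyl(1,3-dioxolan-2-ylmethyl)phosphonium bromide
Product: 4 [(4R,5S)-5-[(E)-3-(1,3-dioxolan-2-yl)allyl]-2,2-dimethyl-1,3-dioxolan-4-yl]methanol (free C7 alcohol, 8R,9S, E C1=C2, C3 as dioxolane)
Conditions: 3 (2.5 equiv), KOt-Bu (2.4 equiv), THF, 0 °C; then 2, 0 °C → rt
Reagents that add atoms: none
Why: Wittig olefination of the open-chain aldehyde tautomer of the lactol with a trialkylphosphonium-derived ylide, which favours the E alkene, adds C2 and C3 as an acetal-masked enal that is inert to the later copper and phosphonate steps, and any Z isomer would converge to the E enal in step 6.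

Step 3
Reactants: 4 C7 alcohol; 5 1-(triphenylphosphoranylidene)propan-2-one
Product: 7 (3E)-4-{(4R,5S)-5-[(E)-3-(1,3-dioxolan-2-yl)allyl]-2,2-dimethyl-1,3-dioxolan-4-yl}but-3-en-2-one, via aldehyde 6 (not isolated)
Conditions: PhI(OAc)2 (1.1 equiv), TEMPO (10 mol %), CH2Cl2, rt; then 5 (2.5 equiv), rt
Reagents that add atoms: none
Why: Oxoammonium (TEMPO) oxidation of the primary alcohol followed in the same flask by Wittig olefination with a stabilised ylide gives the E C6=C7 enone and spares the epimerisable cis-dioxolane aldehyde 6 from isolation.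

Step 4
Reactants: 7 (E)-enone; 8 isopropenylmagnesium bromide
Product: 10 (4S)-4-{(4R,5S)-5-[(E)-3-(1,3-dioxolan-2-yl)allyl]-2,2-dimethyl-1,3-dioxolan-4-yl}-5-methylhex-5-en-2-one (7S 8R 9S), via silyl enol ether 9 (not isolated)
Conditions: 8 (1.5 equiv), CuBr·SMe2 (20 mol %), Me3SiCl (2 equiv), THF, −78 °C; aq NH4Cl; then K2CO3 (cat.), MeOH, 0 °C
Reagents that add atoms: chlorotrimethylsilane, C[Si](C)(C)Cl (its atoms stay in 9 only)
Why: Copper-catalysed, chlorosilane-accelerated conjugate addition of a Grignard reagent to a γ-alkoxy (E)-enone, in which the nucleophile attacks C7 anti to the C8–O bond while H8 eclipses the alkene (Felkin–Anh-type model with minimal allylic 1,3-strain), should set the 7,8-anti relation (7S), and mild methanolysis of 9 returns the methyl ketone.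

Step 5
Reactants: 10 methyl ketone; 11 diethyl [2-(methoxy(methyl)amino)-2-oxoethyl]phosphonate
Product: 12 (E)-α,β-unsaturated Weinreb amide (E C4=C5 carrying C14 methyl; C15 as C(O)N(OMe)Me; 7S,8R,9S; dioxolane at C3)
Conditions: 11 (2 equiv), NaH (1.9 equiv), THF, 0 → 50 °C
Reagents that add atoms: none
Why: Horner–Wadsworth–Emmons olefination of a methyl ketone with a stabilised amide phosphonate is E-selective because the branched C6 chain and the carboxamide end up trans, and the minor Z isomer would be removed by chromatography.

Step 6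
Reactants: 12 Weinreb amide acetal
Product: 13 (E)-enal Weinreb amide (O=C3H–C2H=C1H–C10H2, E; rest as in 12)
Conditions: 0.5 M aq HCl, THF, 0 °C → rt
Reagents that add atoms: water, O
Why: Acid-catalysed hydrolysis of an α,β-unsaturated acetal runs through an allyl-stabilised oxocarbenium ion, is therefore much faster than cleavage of the 8,9-acetonide, and delivers the thermodynamically preferred E enal.

Step 7
Reactants: 13 enal Weinreb amide
Product: 14 (E,E)-silyl dienol ether Weinreb amide (TBSO–C3H=C2H–C1H=C10H–C9, both E)
Conditions: TBSOTf (1.2 equiv), Et3N (2.5 equiv), CH2Cl2, −78 → 0 °C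
Reagents that add atoms: tert-butyldimethylsilyl triflate, CC(C)(C)[Si](C)(C)OS(=O)(=O)C(F)(F)F
Why: Soft enolisation (O-silylation of the s-trans enal and γ-deprotonation at C10 by the amine) is the standard route to 1-silyloxy-1,3-dienes; the s-trans enal gives the E enol ether, the branched dioxolanyl substituent on C10 should turn away from C2–H to give the E C10=C1 bond, and vinylogous deprotonation of the amide is much slower at low temperature.

Step 8
Reactants: 14 silyl dienol ether Weinreb amide
Product: 15 (E,E,E)-trienal with 8,9-acetonide, 7-isopropenyl group and terminal silyl dienol ether (cycloaddition precursor)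
Conditions: i-Bu2AlH (1.2 equiv), THF, −78 °C; pH 7 buffer
Reagents that add atoms: none
Why: Reduction of a Weinreb amide with i-Bu2AlH stops at the chelated tetrahedral intermediate, which releases the enal only on work-up, and the silyl dienol ether, the acetonide and the alkenes are inert at −78 °C.

Step 9
Reactants: 15 (E,E,E)-trienal
Product: 16 trans-fused bicyclic aldehyde: 4β-formyl-3β-(tert-butyldimethylsilyloxy)-5β-methyl-10α-H-7α-isopropenyl-8α,9α-(isopropylidenedioxy)octal-1-ene
Conditions: PhMe (0.01 M), BHT (cat.), 120 °C, sealed tube, base-washed glassware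
Reagents that add atoms: none
Why: The step is a concerted but asynchronous [4+2] cycloaddition in which the HOMO of the 1-silyloxydiene (largest coefficient at C10) meets the LUMO of the β-methyl enal (largest coefficient at C5), so that the tether-enforced pairing C5–C10/C3–C4 is also the electronically matched ortho pairing; the closest known reaction type is the thermal type 1 intramolecular Diels–Alder reaction of (E)-deca-2,7,9-trienals to trans-decalins. Ring A (C1–C5, C10) closes as the new cyclohexene through a boat-like six-centre array, and ring B (C5–C10) closes at the same moment because the four-atom tether C6–C9 folds into a chair while the leading C5–C10 bond forms. C4 and C5 are fixed by suprafacial addition to the E alkene, which keeps formyl and methyl cis, and C3 and C10 are fixed by suprafacial addition to the E,E diene, which puts the silyloxy group and C9 on the same face of ring A. The relation between these two pairs comes from the endo position of the formyl group (tether exo), which places H10 anti to the C5 methyl and so gives the trans fusion with 3β-OTBS, 4β-CHO, 5β-CH3 and 10α-H. The absolute sense comes from C7–C9, since only one diene face lets the chair tether carry the isopropenyl group and O9 equatorially (O8 axial, cis-fused dioxolane), whereas the other face would force isopropenyl, O9 and the C5 methyl into a triple syn-axial array. The step therefore needs endo and π-facial selectivity, secured by secondary orbital overlap of the formyl group and by the resident stereotriad, and it is run without Lewis acid because the allylic C9–O bond next to the electron-rich diene would ionise.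

Step 10
Reactants: 16 bicyclic aldehyde
Product: 17 C15 tosylhydrazone of 16
Conditions: TsNHNH2 (1.1 equiv), THF, 4 Å MS, rt
Reagents that add atoms: p-toluenesulfonyl hydrazide, Cc1ccc(cc1)S(=O)(=O)NN
Why: Condensation of the aldehyde with tosylhydrazide under neutral conditions forms the hydrazone without β-elimination of the 3-silyloxy group or epimerisation of the equatorial C4 substituent.

Step 11
Reactants: 17 tosylhydrazone
Product: 18 4β,5β-dimethyl-3β-(tert-butyldimethylsilyloxy)-7α-isopropenyl-8α,9α-(isopropylidenedioxy)-10α-H-octal-1-ene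
Conditions: catecholborane (2 equiv), CHCl3, −10 °C; then NaOAc·3H2O, reflux
Reagents that add atoms: none
Why: Hydride reduction of a tosylhydrazone (Caglioti-type deoxygenation), loss of sulfinate and extrusion of N2 from the alkyldiazene turn the formyl carbon into the C4 methyl group under conditions too mild for uncatalysed hydroboration of the alkenes.

Step 12
Reactants: 18 silyl ether
Product: 19 3β-allylic alcohol (1-ene; otherwise as 18)
Conditions: Bu4NF, THF, rt → 45 °C
Reagents that add atoms: none
Why: Fluoride-induced cleavage of the silyl ether is driven by the strength of the Si–F bond and leaves acetonide and alkenes untouched.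

Step 13
Reactants: 19 allylic alcohol
Product: 20 1-en-3-one (4β,5β-dimethyl, 10α-H, 7α-isopropenyl, 8α,9α-acetonide)
Conditions: Dess–Martin periodinane, CH2Cl2, 0 °C → rt
Reagents that add atoms: none
Why: Dess–Martin oxidation converts the pseudoaxial allylic alcohol into the enone under near-neutral conditions, which erases the C3 configuration that the cycloaddition left on the wrong face without enolisation toward C4 or C10.

Step 14
Reactants: 20 enone
Product: 21 saturated 3α-alcohol (equatorial OH; 4β,5β-dimethyl, 10α-H, 7α-isopropenyl, 8α,9α-acetonide)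
Conditions: Li (excess), NH3(l)/THF, EtOH, −78 → −33 °C; then NH4Cl
Reagents that add atoms: none
Why: Dissolving-metal (Birch-type) reduction of an enone in the presence of an alcohol passes through enolate and ketone to the saturated carbinol and gives the thermodynamically favoured equatorial 3α-alcohol (hydride reagents would be steered toward the axial alcohol by the syn-axial C5 methyl), while the isolated isopropenyl group is not reduced.

Step 15
Reactants: 21 acetonide alcohol
Product: 22 3α,8α,9α-triol
Conditions: AcOH/H2O (4:1), 50 °C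
Reagents that add atoms: none
Why: Acid-catalysed ketal hydrolysis in aqueous acetic acid frees the cis-8,9-diol under conditions that do not protonate the 1,1-disubstituted alkene.

Step 16
Reactants: 22 triol; 23 hex-2-ynoic acid
Product: 24 3α,9α-bis(hex-2-ynoyloxy)-8α-ol
Conditions: 23 (2.2 equiv), DCC (2.3 equiv), DMAP (cat.), CH2Cl2, −20 → 0 °C
Reagents that add atoms: none
Why: Steglich esterification with two equivalents of acid should acylate the two equatorial hydroxyls O3 and O9 and spare the axial O8–H, which is shielded by the 1,3-diaxial H6 and H10 and by the neighbouring isopropenyl group, and any acyl shift would also favour the equatorial O9 ester.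

Step 17
Reactants: 24 bis-ynoate
Product: 25 target, (3R,4R,5R,7S,8R,9S,10R)-3,9-bis[(Z)-hex-2-enoyloxy]-8-hydroxy-7-isopropenyl-4,5-dimethyl-trans-decalin (eremophilane numbering)
Conditions: H2 (1 atm), Pd/CaCO3 poisoned with Pb(OAc)2 (Lindlar catalyst), quinoline, EtOAc, rt, stopped after two equivalents of H2
Reagents that add atoms: none
Why: Lindlar semihydrogenation adds H2 syn to both ynoates to give the two Z enoates, and the poisoned catalyst does not touch the 1,1-disubstituted isopropenyl alkene.

**Compound list**
1 | 2-deoxy-D-ribose | O=CC[C@H](O)[C@H](O)CO | starting material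
2 | 3,4-O-isopropylidene-2-deoxy-D-erythro-pentopyranose | OC1C[C@@H]2OC(C)(C)O[C@@H]2CO1 | intermediate
3 | tributyl(1,3-dioxolan-2-ylmethyl)phosphonium bromide | CCCC[P+](CCCC)(CCCC)CC1OCCO1.[Br-] | starting material
4 | C7 alcohol with (E)-alkenyl dioxolane | OC[C@H]1OC(C)(C)O[C@H]1C/C=C/C2OCCO2 | intermediate
5 | 1-(triphenylphosphoranylidene)propan-2-one | CC(=O)C=P(c1ccccc1)(c1ccccc1)c1ccccc1 | starting material
6 | C7 aldehyde (cis-dioxolane carbaldehyde) | O=C[C@H]1OC(C)(C)O[C@H]1C/C=C/C2OCCO2 | intermediate
7 | (E)-enone | CC(=O)/C=C/[C@H]1OC(C)(C)O[C@H]1C/C=C/C2OCCO2 | intermediate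
8 | isopropenylmagnesium bromide | C=C(C)[Mg]Br | starting material
9 | trimethylsilyl enol ether of 10 | C=C(C)[C@H](C=C(C)O[Si](C)(C)C)[C@H]1OC(C)(C)O[C@H]1C/C=C/C2OCCO2 | intermediate
10 | (7S,8R,9S) methyl ketone | C=C(C)[C@H](CC(C)=O)[C@H]1OC(C)(C)O[C@H]1C/C=C/C2OCCO2 | intermediate
11 | diethyl [2-(methoxy(methyl)amino)-2-oxoethyl]phosphonate | CCOP(=O)(CC(=O)N(C)OC)OCC | starting material
12 | (E)-unsaturated Weinreb amide acetal | C=C(C)[C@H](C/C(C)=C/C(=O)N(C)OC)[C@H]1OC(C)(C)O[C@H]1C/C=C/C2OCCO2 | intermediate
13 | (E)-enal Weinreb amide | C=C(C)[C@H](C/C(C)=C/C(=O)N(C)OC)[C@H]1OC(C)(C)O[C@H]1C/C=C/C=O | intermediate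
14 | (E,E)-silyl dienol ether Weinreb amide | C=C(C)[C@H](C/C(C)=C/C(=O)N(C)OC)[C@H]1OC(C)(C)O[C@H]1/C=C/C=C/O[Si](C)(C)C(C)(C)C | intermediate
15 | (E,E,E)-trienal, cycloaddition precursor | C=C(C)[C@H](C/C(C)=C/C=O)[C@H]1OC(C)(C)O[C@H]1/C=C/C=C/O[Si](C)(C)C(C)(C)C | intermediate
16 | trans-fused bicyclic aldehyde, cycloadduct | C=C(C)[C@@H]1C[C@]2(C)[C@@H](C=O)[C@@H](O[Si](C)(C)C(C)(C)C)C=C[C@H]2[C@H](OC3(C)C)[C@@H]1O3 | intermediate
17 | C15 tosylhydrazone | C=C(C)[C@@H]1C[C@]2(C)[C@@H](C=NNS(=O)(=O)c3ccc(C)cc3)[C@@H](O[Si](C)(C)C(C)(C)C)C=C[C@H]2[C@H](OC4(C)C)[C@@H]1O4 | intermediate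
18 | 4β-methyl 3β-silyl ether | C=C(C)[C@@H]1C[C@]2(C)[C@@H](C)[C@@H](O[Si](C)(C)C(C)(C)C)C=C[C@H]2[C@H](OC3(C)C)[C@@H]1O3 | intermediate
19 | 3β-allylic alcohol | C=C(C)[C@@H]1C[C@]2(C)[C@@H](C)[C@@H](O)C=C[C@H]2[C@H](OC3(C)C)[C@@H]1O3 | intermediate
20 | 1-en-3-one | C=C(C)[C@@H]1C[C@]2(C)[C@@H](C)C(=O)C=C[C@H]2[C@H](OC3(C)C)[C@@H]1O3 | intermediate
21 | saturated 3α-alcohol acetonide | C=C(C)[C@@H]1C[C@]2(C)[C@@H](C)[C@H](O)CC[C@H]2[C@H](OC3(C)C)[C@@H]1O3 | intermediate
22 | 3α,8α,9α-triol | C=C(C)[C@@H]1C[C@]2(C)[C@@H](C)[C@H](O)CC[C@H]2[C@H](O)[C@@H]1O | intermediate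
23 | hex-2-ynoic acid | CCCC#CC(=O)O | starting material
24 | 3,9-bis(hex-2-ynoate) | C=C(C)[C@@H]1C[C@]2(C)[C@@H](C)[C@H](OC(=O)C#CCCC)CC[C@H]2[C@H](OC(=O)C#CCCC)[C@@H]1O | intermediate
25 | CNP0420276.1 | C=C(C)[C@@H]1C[C@]2(C)[C@@H](C)[C@H](OC(=O)/C=C\CCC)CC[C@H]2[C@H](OC(=O)/C=C\CCC)[C@@H]1O | target

**Step count**
Total step count: 17. Longest linear sequence: 17 steps from 1.

**Steps most likely to fail**

Step 9 (cycloaddition).
- What may go wrong: addition to the β,β-disubstituted enal may need temperatures at which the silyl dienol ether is lost through hydrogen shifts or desilylation, and the angular methyl may erode the endo, trans-fused preference.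
- Fallback idea: give up the acid-sensitive donor so that a Lewis acid can be used, and bring in the C3 oxygen after ring closure. It sets out from 13.
- Diene: Luche reduction (NaBH4, CeCl3·7H2O, MeOH, 0 °C) would give the allylic alcohol F1. ClCO2Me/pyridine would give the allylic methyl carbonate F2. Pd(PPh3)4-catalysed 1,4-elimination (THF, reflux) would give the (E)-terminal diene amide F3, and i-Bu2AlH (−78 °C) the oxygen-free trienal F4.
- Ring closure: Me2AlCl (CH2Cl2, −78 → −20 °C) would promote the intramolecular Diels–Alder reaction that forms the same C3–C4 and C5–C10 bonds and give the trans-fused aldehyde F5.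
- Return: the operations of steps 10 and 11 would lead through the tosylhydrazone F6 to the 4β-methyl olefin F7. Allylic oxidation of the C3 methylene (CrO3·3,5-dimethylpyrazole, CH2Cl2, −20 °C), a reaction type that spares isopropenyl groups, comes back to the route at 20.

Step 7 (silyl dienol ether).
- What may go wrong: γ-deprotonation may start from the rotamer that turns the dioxolanyl group inward and so build a Z C10=C1 bond, which cannot reach the cycloaddition geometry. The silyl triflate may also trigger ionisation of the allylic C9–O bond.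
- Fallback: correct the geometry afterwards under thermodynamic control and do not rely on the kinetic deprotonation. It sets out from 13. The silylation product enriched in the 10Z dienol ether F8 would be equilibrated by reversible thiyl-radical addition (PhSSPh cat., hν, benzene, rt), which funnels 1,3-dienes to the more stable E,E form, and comes back at 14.

Step 16 (double acylation).
- What may go wrong: incomplete discrimination between O9–H and O8–H, over-acylation, or acyl migration under DMAP.
- Fallback: separate the two acylations and let a catalyst choose within the diol. It sets out from 21. Steglich esterification of the only free hydroxyl with 23 would give the 3-O-hexynoyl acetonide F9, and AcOH/H2O the 3-O-hexynoyl 8,9-diol F10.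
- Return: diarylborinic acid catalysis (Ph2BOCH2CH2NH2 10 mol %, i-Pr2NEt, MeCN, rt) with hex-2-ynoyl chloride F11 (from 23, (COCl)2, DMF cat.) binds the cis-diol as a borinate and passes the acyl group to the equatorial O9, which comes back at 24.

**Further compounds**
F1 | step 9 | allylic alcohol from 13 | C=C(C)[C@H](C/C(C)=C/C(=O)N(C)OC)[C@H]1OC(C)(C)O[C@H]1C/C=C/CO
F2 | step 9 | allylic methyl carbonate | C=C(C)[C@H](C/C(C)=C/C(=O)N(C)OC)[C@H]1OC(C)(C)O[C@H]1C/C=C/COC(=O)OC
F3 | step 9 | (E)-terminal diene Weinreb amide | C=C(C)[C@H](C/C(C)=C/C(=O)N(C)OC)[C@H]1OC(C)(C)O[C@H]1/C=C/C=C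
F4 | step 9 | trienal without C3 oxygen | C=C(C)[C@H](C/C(C)=C/C=O)[C@H]1OC(C)(C)O[C@H]1/C=C/C=C
F5 | step 9 | trans-fused aldehyde with C3 methylene | C=C(C)[C@@H]1C[C@]2(C)[C@@H](C=O)CC=C[C@H]2[C@H](OC3(C)C)[C@@H]1O3
F6 | step 9 | tosylhydrazone of F5 | C=C(C)[C@@H]1C[C@]2(C)[C@@H](C=NNS(=O)(=O)c3ccc(C)cc3)CC=C[C@H]2[C@H](OC4(C)C)[C@@H]1O4
F7 | step 9 | 4β-methyl olefin | C=C(C)[C@@H]1C[C@]2(C)[C@@H](C)CC=C[C@H]2[C@H](OC3(C)C)[C@@H]1O3
F8 | step 7 | 10Z isomer of 14 | C=C(C)[C@H](C/C(C)=C/C(=O)N(C)OC)[C@H]1OC(C)(C)O[C@H]1/C=C\C=C\O[Si](C)(C)C(C)(C)C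
F9 | step 16 | 3-O-hex-2-ynoyl acetonide | C=C(C)[C@@H]1C[C@]2(C)[C@@H](C)[C@H](OC(=O)C#CCCC)CC[C@H]2[C@H](OC3(C)C)[C@@H]1O3
F10 | step 16 | 3-O-hex-2-ynoyl 8,9-diol | C=C(C)[C@@H]1C[C@]2(C)[C@@H](C)[C@H](OC(=O)C#CCCC)CC[C@H]2[C@H](O)[C@@H]1O
F11 | step 16 | hex-2-ynoyl chloride | CCCC#CC(=O)Cl
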